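**Retrosynthetic overview**
1. Target 18 ⇐ tris-MOM ether 17 (acetal removal) ⇐ 6-iodoisoflavone 15 + prenylstannane 16 (C6–prenyl bond, Stille).
2. 15 ⇐ ring B alcohol 7 + 3,6-diiodochromone 12 (C3–C1′ bond: lithiation, borylation, Suzuki–Miyaura at the 3-iodide only).
3. 12 ⇐ 2,4,6-trihydroxyacetophenone 8: ring A is bought, ring C is closed by enaminone iodocyclisation, then C6 is iodinated under direction of the free 5-OH.
4. 7 ⇐ dioxolanone 4 (MeLi opening, Wittig) ⇐ aryl iodide 2 + acid 3: key Ar–CH2 bond by visible-light nickel/photoredox decarboxylative coupling; ring B is bought.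
5. The single stereocentre (R) is bought in 3, the acetonide of (R)-malic acid, and never takes part in a bond change. Ring order: A and B purchased, C formed in step 6.

Assumption: [(4R)-2,2-dimethyl-5-oxo-1,3-dioxolan-4-yl]acetic acid 3, 2-iodoresorcinol 1, 2,4,6-trihydroxyacetophenone 8 and tributyl(3-methylbut-2-enyl)stannane 16 are taken as purchasable.

**Route**

Step 1
Reactants: 1 2-iodobenzene-1,3-diol
Product: 2 2-iodo-1,3-bis(methoxymethoxy)benzene
Conditions: NaH (2.4 equiv), MOMCl (2.3 equiv), DMF, 0 °C → rt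
Reagents that add atoms: chloromethyl methyl ether, COCCl
Why: Williamson O-alkylation of both phenoxides; the small MOM acetals keep the flanked C–I bond accessible and later direct the ring lithiation.

Step 2
Reactants: 2 2-iodo-1,3-bis(methoxymethoxy)benzene; 3 [(4R)-2,2-dimethyl-5-oxo-1,3-dioxolan-4-yl]acetic acid
Product: 4 (5R)-5-[2,6-bis(methoxymethoxy)benzyl]-2,2-dimethyl-1,3-dioxolan-4-one
Conditions: 3 (1.5 equiv), 4CzIPN (2 mol%), NiBr2·dme (10 mol%), 4,4′-di-tert-butyl-2,2′-bipyridine (15 mol%), Cs2CO3 (1.5 equiv), phthalimide (1 equiv), degassed DMSO, 450 nm LEDs, 30 °C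
Reagents that add atoms: none
Why: Proposed new method: a nickel/photoredox decarboxylative C(sp2)–C(sp3) coupling not yet shown for a doubly ortho-alkoxylated aryl iodide paired with a β-oxygenated, unstabilised primary carboxylate, in which excited 4CzIPN oxidises the caesium carboxylate of 3, loss of CO2 gives the primary exocyclic CH2 radical (the adjacent (R) centre bought in 3 is never a radical or anion site and is carried through unchanged), zerovalent nickel adds oxidatively to the C–I bond of 2 (an ortho MOM oxygen can bind hemilabile and stabilise the crowded aryl–nickel species), radical capture gives an aryl(alkyl) trivalent nickel that reductively eliminates the Ar–CH2 bond, and the reduced photocatalyst returns nickel to the zerovalent state; the closest known reaction type is the dual nickel/photoredox decarboxylative arylation of aliphatic carboxylic acids with unhindered aryl halides.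

Step 3
Reactants: 4 (5R)-5-[2,6-bis(methoxymethoxy)benzyl]-2,2-dimethyl-1,3-dioxolan-4-one
Product: 6 (3R)-4-[2,6-bis(methoxymethoxy)phenyl]-3-hydroxybutan-2-one, via lithium hemiketal alkoxide 5 (not isolated)
Conditions: MeLi (1.15 equiv), THF, −78 °C; AcOH (1.5 equiv), −78 °C → rt
Reagents that add atoms: methyllithium, [Li]C
Why: Nucleophilic acyl addition to the dioxolanone gives a tetrahedral lithium hemiketal alkoxide that is stable at −78 °C and blocks a second addition; protonation releases acetone and the α-hydroxy methyl ketone with the stereocentre untouched.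

Step 4
Reactants: 6 (3R)-4-[2,6-bis(methoxymethoxy)phenyl]-3-hydroxybutan-2-one
Product: 7 (2R)-1-[2,6-bis(methoxymethoxy)phenyl]-3-methylbut-3-en-2-ol
Conditions: Ph3PCH3Br (3.0 equiv), KOt-Bu (2.9 equiv), THF, 0 °C; then 6, 0 °C → rt
Reagents that add atoms: methyltriphenylphosphonium bromide, C[P+](c1ccccc1)(c1ccccc1)c1ccccc1.[Br-]
Why: Wittig methylenation; excess ylide first forms the alkoxide, which suppresses enolisation toward the carbinol carbon, so the (R) centre is kept while the ketone becomes the isopropenyl group.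

Step 5
Reactants: 8 1-(2,4,6-trihydroxyphenyl)ethanone
Product: 9 1-[2,6-dihydroxy-4-(methoxymethoxy)phenyl]ethanone
Conditions: MOMCl (1.0 equiv), K2CO3 (1.1 equiv), acetone, 0 °C → rt
Reagents that add atoms: chloromethyl methyl ether, COCCl
Why: Selective Williamson O-alkylation of the para hydroxyl, the most acidic one and the only one not hydrogen-bonded to the acetyl carbonyl.

Step 6
Reactants: 9 1-[2,6-dihydroxy-4-(methoxymethoxy)phenyl]ethanone
Product: 11 5-hydroxy-3-iodo-7-(methoxymethoxy)-4H-chromen-4-one, via enaminone 10 (not isolated)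
Conditions: t-BuOCH(NMe2)2 (1.5 equiv), THF, 60 °C; evaporate; I2 (1.2 equiv), CHCl3, rt
Reagents that add atoms: tert-butoxybis(dimethylamino)methane, CN(C)C(OC(C)(C)C)N(C)C; iodine, II
Why: Condensation of the methyl ketone with the aminal ester (which cannot O-methylate the free phenols) gives the enaminone, and iodine then triggers the iodocyclisation of o-hydroxyaryl enaminones (α-iodination, oxa-Michael closure of ring C by either of the two equivalent ortho hydroxyls, loss of dimethylamine).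

Step 7
Reactants: 11 5-hydroxy-3-iodo-7-(methoxymethoxy)-4H-chromen-4-one
Product: 12 5-hydroxy-3,6-diiodo-7-(methoxymethoxy)-4H-chromen-4-one
Conditions: BnMe3N·ICl2 (1.1 equiv), CaCO3 (1.5 equiv), CH2Cl2/MeOH (5:2), rt
Reagents that add atoms: benzyltrimethylammonium dichloroiodate, C[N+](C)(C)Cc1ccccc1.Cl[I-]Cl
Why: Electrophilic aromatic iodination; with the 5-hydroxyl free and the 7-oxygen alkylated, dichloroiodate attacks C6 (ortho to the free phenol, between both oxygens) in preference to C8, the pattern established for 5-hydroxy-7-alkoxychromones, and CaCO3 traps HCl so the MOM ether survives.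

Step 8
Reactants: 7 (2R)-1-[2,6-bis(methoxymethoxy)phenyl]-3-methylbut-3-en-2-ol; 12 5-hydroxy-3,6-diiodo-7-(methoxymethoxy)-4H-chromen-4-one
Product: 15 5-hydroxy-3-{3-[(2R)-2-hydroxy-3-methylbut-3-en-1-yl]-2,4-bis(methoxymethoxy)phenyl}-6-iodo-7-(methoxymethoxy)-4H-chromen-4-one, via dilithiated aryl alkoxide 13 (not isolated), via lithium triisopropyl borate 14 (not isolated)
Conditions: n-BuLi (2.3 equiv), TMEDA (2.3 equiv), THF, −20 → 0 °C; B(Oi-Pr)3 (2.5 equiv), −78 °C → rt; then 12 (0.85 equiv), Pd(dppf)Cl2 (5 mol%), aq. K3PO4 (0.5 M), THF, 40 °C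
Reagents that add atoms: n-butyllithium, [Li]CCCC (lithium of 13 and 14 only); triisopropyl borate, CC(C)OB(OC(C)C)OC(C)C (borate of 14 only)
Why: Directed ortho-metalation (after O-deprotonation one of the two equivalent ring positions ortho to a MOM ether is lithiated), borylation, then Suzuki–Miyaura coupling in which zerovalent palladium inserts into the electron-poor 3-iodoenone C–I bond far faster than into the electron-rich C6–I bond flanked by a phenoxide and a MOM ether.

Step 9
Reactants: 15 5-hydroxy-3-{3-[(2R)-2-hydroxy-3-methylbut-3-en-1-yl]-2,4-bis(methoxymethoxy)phenyl}-6-iodo-7-(methoxymethoxy)-4H-chromen-4-one; 16 tributyl(3-methylbut-2-en-1-yl)stannane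
Product: 17 5-hydroxy-3-{3-[(2R)-2-hydroxy-3-methylbut-3-en-1-yl]-2,4-bis(methoxymethoxy)phenyl}-7-(methoxymethoxy)-6-(3-methylbut-2-en-1-yl)-4H-chromen-4-one
Conditions: 16 (1.5 equiv), Pd(PPh3)4 (10 mol%), degassed DMF, 90 °C
Reagents that add atoms: none
Why: Stille coupling of the remaining aryl iodide; reductive elimination from the aryl(allyl)palladium species at the less hindered terminus gives the linear 3-methylbut-2-enyl group at C6.

Step 10
Reactants: 17 5-hydroxy-3-{3-[(2R)-2-hydroxy-3-methylbut-3-en-1-yl]-2,4-bis(methoxymethoxy)phenyl}-7-(methoxymethoxy)-6-(3-methylbut-2-en-1-yl)-4H-chromen-4-one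
Product: 18 5,7-dihydroxy-3-{2,4-dihydroxy-3-[(2R)-2-hydroxy-3-methylbut-3-en-1-yl]phenyl}-6-(3-methylbut-2-en-1-yl)-4H-chromen-4-one
Conditions: HCl (1.25 M in MeOH), THF, 0 °C → rt
Reagents that add atoms: none
Why: Acid-catalysed transacetalisation (methanolysis) of the three aryl MOM ethers under cold, dilute conditions chosen to spare the prenyl group, the allylic alcohol and its stereocentre.

**Compound list**
1 | 2-iodobenzene-1,3-diol | Oc1cccc(O)c1I | starting material
2 | 2-iodo-1,3-bis(methoxymethoxy)benzene | COCOc1cccc(OCOC)c1I | intermediate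
3 | [(4R)-2,2-dimethyl-5-oxo-1,3-dioxolan-4-yl]acetic acid | O=C1OC(C)(C)O[C@@H]1CC(=O)O | starting material
4 | (5R)-5-[2,6-bis(methoxymethoxy)benzyl]-2,2-dimethyl-1,3-dioxolan-4-one | O=C1OC(C)(C)O[C@@H]1Cc1c(OCOC)cccc1OCOC | intermediate
5 | lithium (5R)-5-[2,6-bis(methoxymethoxy)benzyl]-2,2,4-trimethyl-1,3-dioxolan-4-olate (both C4 epimers) | [Li]OC1(C)OC(C)(C)O[C@@H]1Cc1c(OCOC)cccc1OCOC | intermediate
6 | (3R)-4-[2,6-bis(methoxymethoxy)phenyl]-3-hydroxybutan-2-one | CC(=O)[C@H](O)Cc1c(OCOC)cccc1OCOC | intermediate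
7 | (2R)-1-[2,6-bis(methoxymethoxy)phenyl]-3-methylbut-3-en-2-ol | C=C(C)[C@H](O)Cc1c(OCOC)cccc1OCOC | intermediate
8 | 1-(2,4,6-trihydroxyphenyl)ethanone | CC(=O)c1c(O)cc(O)cc1O | starting material
9 | 1-[2,6-dihydroxy-4-(methoxymethoxy)phenyl]ethanone | CC(=O)c1c(O)cc(OCOC)cc1O | intermediate
10 | (E)-1-[2,6-dihydroxy-4-(methoxymethoxy)phenyl]-3-(dimethylamino)prop-2-en-1-one | CN(C)/C=C/C(=O)c1c(O)cc(OCOC)cc1O | intermediate
11 | 5-hydroxy-3-iodo-7-(methoxymethoxy)-4H-chromen-4-one | O=c1c(I)coc2cc(OCOC)cc(O)c12 | intermediate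
12 | 5-hydroxy-3,6-diiodo-7-(methoxymethoxy)-4H-chromen-4-one | O=c1c(I)coc2cc(OCOC)c(I)c(O)c12 | intermediate
13 | lithium (2R)-1-[3-lithio-2,6-bis(methoxymethoxy)phenyl]-3-methylbut-3-en-2-olate | C=C(C)[C@H](O[Li])Cc1c(OCOC)ccc([Li])c1OCOC | intermediate
14 | lithium {3-[(2R)-2-(lithiooxy)-3-methylbut-3-en-1-yl]-2,4-bis(methoxymethoxy)phenyl}triisopropoxyborate | [Li+].C=C(C)[C@H](O[Li])Cc1c(OCOC)ccc([B-](OC(C)C)(OC(C)C)OC(C)C)c1OCOC | intermediate
15 | 5-hydroxy-3-{3-[(2R)-2-hydroxy-3-methylbut-3-en-1-yl]-2,4-bis(methoxymethoxy)phenyl}-6-iodo-7-(methoxymethoxy)-4H-chromen-4-one | C=C(C)[C@H](O)Cc1c(OCOC)ccc(-c2coc3cc(OCOC)c(I)c(O)c3c2=O)c1OCOC | intermediate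
16 | tributyl(3-methylbut-2-en-1-yl)stannane | CC(C)=CC[Sn](CCCC)(CCCC)CCCC | starting material
17 | 5-hydroxy-3-{3-[(2R)-2-hydroxy-3-methylbut-3-en-1-yl]-2,4-bis(methoxymethoxy)phenyl}-7-(methoxymethoxy)-6-(3-methylbut-2-en-1-yl)-4H-chromen-4-one | C=C(C)[C@H](O)Cc1c(OCOC)ccc(-c2coc3cc(OCOC)c(CC=C(C)C)c(O)c3c2=O)c1OCOC | intermediate
18 | 5,7-dihydroxy-3-{2,4-dihydroxy-3-[(2R)-2-hydroxy-3-methylbut-3-en-1-yl]phenyl}-6-(3-methylbut-2-en-1-yl)-4H-chromen-4-one | C=C(C)[C@H](O)Cc1c(O)ccc(-c2coc3cc(O)c(CC=C(C)C)c(O)c3c2=O)c1O | target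

**Step count and risks**

Total step count: 10 (steps 1–4 build ring B with its side chain, steps 5–7 build rings A and C, steps 8–10 join and finish).
Longest linear sequence: 7 steps (1 → 2 → 4 → 6 → 7 → 15 → 17 → 18).

The three steps most likely to fail are steps 2, 8 and 10.

Step 2 (the proposed new coupling) may stall at the crowded aryl–nickel stage or give hydrodeiodination. The fallback is known chemistry; it sets out from 2 and comes back at 6. Iodine–magnesium exchange on 2 with i-PrMgCl·LiCl (THF, −20 °C) gives the aryl Grignard reagent. With CuI (10 mol%) at −40 °C it opens purchased methyl (2R)-oxirane-2-carboxylate (COC(=O)[C@H]1CO1) at the terminal carbon, leaving the stereocentre untouched, to give methyl (2R)-3-[2,6-bis(methoxymethoxy)phenyl]-2-hydroxypropanoate F1. MeNH(OMe)·HCl with i-PrMgCl converts F1 into (2R)-3-[2,6-bis(methoxymethoxy)phenyl]-2-hydroxy-N-methoxy-N-methylpropanamide F2, and MeMgBr (3 equiv, 0 °C) then gives ketone 6.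

Step 8 may suffer from competing alkoxide-directed allylic lithiation, protodeboronation of the electron-rich borate, or over-coupling at C6–I. The fallback sets out from 7 and comes back at 15, replacing the free alkoxide and the boron reagent by a silyl ether and an isolable stannane. TBSCl and imidazole (DMF) give tert-butyl{[(2R)-1-[2,6-bis(methoxymethoxy)phenyl]-3-methylbut-3-en-2-yl]oxy}dimethylsilane F3. n-BuLi/TMEDA then Bu3SnCl gives tributyl{3-[(2R)-2-(tert-butyldimethylsilyloxy)-3-methylbut-3-en-1-yl]-2,4-bis(methoxymethoxy)phenyl}stannane F4. Stille coupling with 12 (Pd(PPh3)4, CuI, DMF, 50 °C) at the 3-iodide gives 3-{3-[(2R)-2-(tert-butyldimethylsilyloxy)-3-methylbut-3-en-1-yl]-2,4-bis(methoxymethoxy)phenyl}-5-hydroxy-6-iodo-7-(methoxymethoxy)-4H-chromen-4-one F5, and TBAF (THF, 0 °C) returns 15.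

Step 10 may cyclise an ortho phenol onto the protonated isopropenyl or prenyl group, or ionise the allylic alcohol. The fallback sets out from 17 and comes back at 18, replacing Brønsted-acid solvolysis by silyl triflate acetal exchange. TMSOTf and 2,2′-bipyridyl (CH2Cl2, 0 °C → rt) convert the aryl MOM ethers through bipyridinium salts into silyl ethers and silylate the free hydroxyls, giving 3-{3-[(2R)-3-methyl-2-(trimethylsilyloxy)but-3-en-1-yl]-2,4-bis(trimethylsilyloxy)phenyl}-6-(3-methylbut-2-en-1-yl)-5,7-bis(trimethylsilyloxy)-4H-chromen-4-one F6. Water at neutral pH then hydrolyses F6 to 18.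

**Further compounds**
F1 | step 2 | methyl (2R)-3-[2,6-bis(methoxymethoxy)phenyl]-2-hydroxypropanoate | COC(=O)[C@H](O)Cc1c(OCOC)cccc1OCOC
F2 | step 2 | (2R)-3-[2,6-bis(methoxymethoxy)phenyl]-2-hydroxy-N-methoxy-N-methylpropanamide | CON(C)C(=O)[C@H](O)Cc1c(OCOC)cccc1OCOC
F3 | step 8 | tert-butyl{[(2R)-1-[2,6-bis(methoxymethoxy)phenyl]-3-methylbut-3-en-2-yl]oxy}dimethylsilane | C=C(C)[C@H](O[Si](C)(C)C(C)(C)C)Cc1c(OCOC)cccc1OCOC
F4 | step 8 | tributyl{3-[(2R)-2-(tert-butyldimethylsilyloxy)-3-methylbut-3-en-1-yl]-2,4-bis(methoxymethoxy)phenyl}stannane | C=C(C)[C@H](O[Si](C)(C)C(C)(C)C)Cc1c(OCOC)ccc([Sn](CCCC)(CCCC)CCCC)c1OCOC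
F5 | step 8 | 3-{3-[(2R)-2-(tert-butyldimethylsilyloxy)-3-methylbut-3-en-1-yl]-2,4-bis(methoxymethoxy)phenyl}-5-hydroxy-6-iodo-7-(methoxymethoxy)-4H-chromen-4-one | C=C(C)[C@H](O[Si](C)(C)C(C)(C)C)Cc1c(OCOC)ccc(-c2coc3cc(OCOC)c(I)c(O)c3c2=O)c1OCOC
F6 | step 10 | 3-{3-[(2R)-3-methyl-2-(trimethylsilyloxy)but-3-en-1-yl]-2,4-bis(trimethylsilyloxy)phenyl}-6-(3-methylbut-2-en-1-yl)-5,7-bis(trimethylsilyloxy)-4H-chromen-4-one | C=C(C)[C@H](O[Si](C)(C)C)Cc1c(O[Si](C)(C)C)ccc(-c2coc3cc(O[Si](C)(C)C)c(CC=C(C)C)c(O[Si](C)(C)C)c3c2=O)c1O[Si](C)(C)C
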